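**Overview**

- Retrosynthetic cuts: the C7–C8 bond of the tetrahydrofuran (carbenoid C–H insertion); the C9(=O)–O–C7' bond of a temporary lactone (reverse of a reductive opening); the C7–O–C9' benzylic ether; and, in each dihydrobenzofuran, the C2–C3 bond, the aryl–C3 bond (to ethyl diazoacetate) and the ArO–CH2 ether.
- Forward order: outer dihydrobenzofuran (phenol ether, diazoacetate coupling, C–H insertion), then the inner one by the same three operations; the two ring esters are reduced and capped as pivalates; the lactone is made separately by aldol/lactonisation; ether union; diazo transfer; the tetrahydrofuran closes last on the lactone; reductive lactone opening and deprotection.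
- Enabling feature: each of the three five-membered O-heterocycles (tetrahydrofuran O–C7–C8–C8'–C9', dihydrobenzofurans O1–C2–C3–C3a–C7a) contains O–CH(aryl)–CH(CH2OH), the imprint of an ArCH2–O ether C–H insertion. In the tetrahydrofuran the C7 aryl, C9 on C8 and C7' on C8' are all cis, so C9 and C7' can be tied as a γ-aryl lactone whose obligatory cis fusion imposes this contra-thermodynamic array.
- Stereochemistry: C2 of each dihydrobenzofuran comes from one of the two enantiomers of Rh2(PTTL)4, C3 from base epimerisation to trans; C8' from an Evans syn-aldol with (S)-4-benzyloxazolidin-2-one; C7 and C8 are relayed from C8' in the key step; C7' is temporary and ends as CH2.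

Key step: step 23

Remarks
- Locants: lignan locants carry a "C" (tetrahydrofuran O–C7–C8–C8'–C9', C9 on C8, C7' on C8'); bare numbers are benzofuran locants of the 2,5'-linked bis(dihydrobenzofuran), inner ring unprimed, outer ring primed.
- Abbreviations: ArSi = 3-methoxy-4-[(triisopropylsilyl)oxy]phenyl; BDB-Piv = (2R,3S,2'S,3'R)-2'-[4-(benzyloxy)-3-methoxyphenyl]-7,7'-dimethoxy-3,3'-bis[(pivaloyloxy)methyl]-2,3,2',3'-tetrahydro-2,5'-bi-1-benzofuran-5-yl.
- Assumption: Rh2(S-PTTL)4 is taken to give the (2R)-cis-dihydrobenzofuran in this substrate class, so Rh2(R-PTTL)4 is used for the outer ring (2S) and Rh2(S-PTTL)4 for the inner ring (2R); if the sense of induction were the reverse, the two catalysts would be exchanged.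

**Route**

Step 1
Reactants: 1 4-(benzyloxy)-3-methoxybenzyl alcohol; 2 5-iodovanillin
Product: 3 4-{[4-(benzyloxy)-3-methoxybenzyl]oxy}-3-iodo-5-methoxybenzaldehyde
Conditions: PPh3, DIAD, THF, 0 °C to rt
Reagents that add atoms: none
Why: Mitsunobu etherification of an acidic phenol (formyl and iodo substituents) with a primary electron-rich benzylic alcohol runs under neutral conditions and should leave the aldehyde and the aryl iodide untouched.

Step 2
Reactants: 3 aryl iodide; 4 ethyl diazoacetate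
Product: 5 ethyl 2-(2-{[4-(benzyloxy)-3-methoxybenzyl]oxy}-5-formyl-3-methoxyphenyl)-2-diazoacetate
Conditions: Pd(PPh3)4 (5 mol%), Ag2CO3 (0.5 equiv), Et3N, toluene, rt
Reagents that add atoms: none
Why: Palladium-catalysed cross-coupling of an aryl iodide with the C–H bond of ethyl diazoacetate (oxidative addition to zerovalent palladium, deprotonative transfer of the diazo carbon, reductive elimination) is a known route to aryldiazoacetates that keeps the diazo group and tolerates aldehydes and ethers at room temperature.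

Step 3
Reactants: 5 aryldiazoacetate
Product: 6 ethyl (2S,3R)-2-[4-(benzyloxy)-3-methoxyphenyl]-5-formyl-7-methoxy-2,3-dihydro-1-benzofuran-3-carboxylate (2,3-cis)
Conditions: Rh2(R-PTTL)4 (dirhodium tetrakis[N-phthaloyl-(R)-tert-leucinate], 2 mol%), toluene, −60 °C
Reagents that add atoms: none
Why: Enantioselective intramolecular 1,5 C–H insertion of the aryl(ester) rhodium carbene into the benzylic C–H of the neighbouring ArCH2–O ether closes the dihydrofuran ring; the chiral carboxylate catalyst sets C2 (2S) and the concerted insertion gives the 2,3-cis ester kinetically.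

Step 4
Reactants: 6 cis aldehyde
Product: 7 ethyl (2S,3R)-2-[4-(benzyloxy)-3-methoxyphenyl]-5-(hydroxymethyl)-7-methoxy-2,3-dihydro-1-benzofuran-3-carboxylate (2,3-cis)
Conditions: NaBH4, EtOH–THF, 0 °C
Reagents that add atoms: none
Why: Borohydride reduction of an aryl aldehyde is chemoselective over the ethyl ester at 0 °C and gives the benzylic alcohol needed for the next ether.

Step 5
Reactants: 7 cis alcohol
Product: 8 ethyl (2S,3S)-2-[4-(benzyloxy)-3-methoxyphenyl]-5-(hydroxymethyl)-7-methoxy-2,3-dihydro-1-benzofuran-3-carboxylate (2,3-trans)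
Conditions: NaOEt (0.5 equiv), EtOH, rt
Reagents that add atoms: none
Why: Thermodynamic epimerisation through the ester enolate moves the C3 ester trans to the C2 aryl group; C2 is untouched because expulsion of the ring oxygen from the enolate would be a stereoelectronically disfavoured reverse 5-endo process, and ethoxide matches the ester.

Step 6
Reactants: 8 trans alcohol; 2 5-iodovanillin
Product: 9 ethyl (2S,3S)-2-[4-(benzyloxy)-3-methoxyphenyl]-5-[(4-formyl-2-iodo-6-methoxyphenoxy)methyl]-7-methoxy-2,3-dihydro-1-benzofuran-3-carboxylate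
Conditions: PPh3, DIAD, THF, 0 °C to rt
Reagents that add atoms: none
Why: A second Mitsunobu etherification, of the same type as step 1, joins the benzylic alcohol to the acidic iodophenol without base strong enough to disturb the C3 centre.

Step 7
Reactants: 9 aryl iodide; 4 ethyl diazoacetate
Product: 10 ethyl (2S,3S)-2-[4-(benzyloxy)-3-methoxyphenyl]-5-{[2-(1-diazo-2-ethoxy-2-oxoethyl)-4-formyl-6-methoxyphenoxy]methyl}-7-methoxy-2,3-dihydro-1-benzofuran-3-carboxylate
Conditions: Pd(PPh3)4 (5 mol%), Ag2CO3 (0.5 equiv), Et3N, toluene, rt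
Reagents that add atoms: none
Why: The same palladium-catalysed aryl iodide/diazoacetate cross-coupling as in step 2, whose mild amine base should not epimerise the existing trans ester.

Step 8
Reactants: 10 aryldiazoacetate
Product: 11 diethyl (2R,3S,2'S,3'S)-2'-[4-(benzyloxy)-3-methoxyphenyl]-5-formyl-7,7'-dimethoxy-2,3,2',3'-tetrahydro-2,5'-bi-1-benzofuran-3,3'-dicarboxylate (inner ring cis, outer ring trans)
Conditions: Rh2(S-PTTL)4 (dirhodium tetrakis[N-phthaloyl-(S)-tert-leucinate], 2 mol%), toluene, −60 °C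
Reagents that add atoms: none
Why: The same enantioselective 1,5 C–H insertion as in step 3, now into the benzylic ether C–H next to the outer ring; the mirror-image catalyst sets the inner C2 as R (catalyst control over the remote outer stereocentres) and the ester again arrives cis.

Step 9
Reactants: 11 inner-cis diester
Product: 12 diethyl (2R,3R,2'S,3'S)-2'-[4-(benzyloxy)-3-methoxyphenyl]-5-formyl-7,7'-dimethoxy-2,3,2',3'-tetrahydro-2,5'-bi-1-benzofuran-3,3'-dicarboxylate (both rings trans)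
Conditions: NaOEt (0.5 equiv), EtOH, rt
Reagents that add atoms: none
Why: Base epimerisation of the inner C3 ester to trans as in step 5; the outer ring is already at equilibrium and the non-enolisable aldehyde is inert to catalytic ethoxide.

Step 10
Reactants: 12 trans,trans diester aldehyde
Product: 13 [(2R,3S,2'S,3'R)-2'-[4-(benzyloxy)-3-methoxyphenyl]-7,7'-dimethoxy-2,3,2',3'-tetrahydro-2,5'-bi-1-benzofuran-3,3',5-triyl]trimethanol
Conditions: LiAlH4, THF, 0 °C
Reagents that add atoms: none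
Why: Hydride reduction converts both esters (and the aldehyde) into primary alcohols; the esters are removed at this point because their tertiary benzylic α-hydrogens are more acidic than the lactone CH2 that has to be deprotonated selectively in step 21.

Step 11
Reactants: 13 triol
Product: 14 (2R,3S,2'S,3'R)-2'-[4-(benzyloxy)-3-methoxyphenyl]-3,3'-bis(hydroxymethyl)-7,7'-dimethoxy-2,3,2',3'-tetrahydro-2,5'-bi-1-benzofuran-5-carbaldehyde
Conditions: MnO2 (activated, excess), CH2Cl2, rt
Reagents that add atoms: none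
Why: Manganese dioxide oxidises benzylic alcohols selectively and leaves the two aliphatic primary alcohols untouched, which differentiates the three hydroxyl groups.

Step 12
Reactants: 14 aldehyde diol
Product: 15 (2R,3S,2'S,3'R)-2'-[4-(benzyloxy)-3-methoxyphenyl]-5-formyl-7,7'-dimethoxy-2,3,2',3'-tetrahydro-2,5'-bi-1-benzofuran-3,3'-diyl]bis(methylene) bis(2,2-dimethylpropanoate)
Conditions: PivCl, pyridine, DMAP (cat.), CH2Cl2, 0 °C to rt
Reagents that add atoms: pivaloyl chloride, CC(C)(C)C(=O)Cl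
Why: Acylation of the two primary alcohols gives pivalates, which have no α-hydrogen, resist LiHMDS at −78 °C, fluoride and borohydride, and fall off in the LiAlH4 step that is needed at the end anyway.

Step 13
Reactants: 15 bis-pivalate aldehyde
Product: 16 BDB-Piv-methanol (the 5-hydroxymethyl bis-pivalate)
Conditions: NaBH4, MeOH–THF, 0 °C
Reagents that add atoms: none
Why: Chemoselective borohydride reduction of the aryl aldehyde in the presence of hindered pivalate esters regenerates the benzylic alcohol.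

Step 14
Reactants: 16 benzylic alcohol
Product: 17 BDB-Piv-methyl 2,2,2-trichloroacetimidate
Conditions: Cl3CCN, DBU (10 mol%), CH2Cl2, 0 °C; used crude
Reagents that add atoms: trichloroacetonitrile, N#CC(Cl)(Cl)Cl
Why: Base-catalysed addition of the alcohol to trichloroacetonitrile gives the benzylic trichloroacetimidate, the standard donor for acid-catalysed transfer of electron-rich (4-alkoxybenzyl-type) groups.

Step 15
Reactants: 18 vanillin
Product: 19 3-methoxy-4-[(triisopropylsilyl)oxy]benzaldehyde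
Conditions: TIPSCl, imidazole, DMF, rt
Reagents that add atoms: triisopropylsilyl chloride, CC(C)[Si](Cl)(C(C)C)C(C)C
Why: Silylation of the phenol gives a robust aryl silyl ether that survives boron aldol, mild hydroperoxide, borane, Lewis acid and amide base, and can later be removed by fluoride to release the phenoxide exactly when it is needed.

Step 16
Reactants: 20 (S)-4-benzyl-1,3-oxazolidin-2-one; 21 methyl 4-chloro-4-oxobutanoate
Product: 22 methyl 4-[(4S)-4-benzyl-2-oxo-1,3-oxazolidin-3-yl]-4-oxobutanoate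
Conditions: n-BuLi, THF, −78 °C; then 21, −78 to 0 °C
Reagents that add atoms: none
Why: N-Acylation of the lithiated oxazolidinone with the acid chloride is the standard way to install the auxiliary and is selective for the acyl chloride over the methyl ester.

Step 17
Reactants: 22 succinyl imide; 19 silylated vanillin
Product: 24 (4S)-4-benzyl-3-{[(2S,3S)-2-ArSi-5-oxooxolan-3-yl]carbonyl}-1,3-oxazolidin-2-one (trans lactone), via syn-aldol adduct 23 (not isolated)
Conditions: Bu2BOTf, iPr2NEt, CH2Cl2, 0 °C; 19, −78 to 0 °C; pH 7 buffer, MeOH, H2O2; then PPTS (cat.), CH2Cl2, rt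
Reagents that add atoms: none
Why: Evans syn-aldol through the Z boron enolate of the imide in a chair transition state in which the benzyl group of the auxiliary shields one enolate face sets C8' and C7'; the aldol oxygen then closes the five-membered lactone onto the methyl ester, and the syn adduct necessarily gives the 4,5-trans lactone.

Step 18
Reactants: 24 lactone imide
Product: 25 (2S,3S)-2-ArSi-5-oxooxolane-3-carboxylic acid
Conditions: LiOH, H2O2, THF–H2O, 0 °C; Na2SO3; 1 M HCl to pH 3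
Reagents that add atoms: hydrogen peroxide, OO
Why: Hydroperoxide attacks the exocyclic imide carbonyl selectively and releases the recoverable auxiliary; any lactone opened by base closes again on acidification because only the γ-lactone is accessible, and the trans arrangement is the thermodynamic one.

Step 19
Reactants: 25 lactone acid
Product: 26 (4R,5S)-4-(hydroxymethyl)-5-ArSi-oxolan-2-one
Conditions: BH3·SMe2, THF, 0 °C to rt; MeOH quench
Reagents that add atoms: none
Why: Borane reduces a carboxylic acid through its acyloxyborane much faster than a lactone, so the acid becomes the C9' hydroxymethyl group with the lactone intact.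

Step 20
Reactants: 17 trichloroacetimidate; 26 lactone alcohol
Product: 27 (4R,5S)-4-{[(BDB-Piv)methoxy]methyl}-5-ArSi-oxolan-2-one
Conditions: TMSOTf (5 mol%), 4 Å MS, CH2Cl2, −78 °C; Et3N quench
Reagents that add atoms: none
Why: Acid-catalysed benzyl transfer from a trichloroacetimidate, driven by release of neutral trichloroacetamide, etherifies the primary alcohol at low temperature without base, which would trigger translactonisation, and the brief catalytic acid should spare pivalates, the silyl ether and the ring ethers.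

Step 21
Reactants: 27 lactone ether
Product: 28 (4R,5S)-4-{[(BDB-Piv)methoxy]methyl}-5-ArSi-3-(trifluoroacetyl)oxolan-2-one (C3 epimers and enol; used crude)
Conditions: LiHMDS (1.1 equiv), THF, −78 °C; CF3CO2CH2CF3; 1 M HCl work-up
Reagents that add atoms: 2,2,2-trifluoroethyl trifluoroacetate, O=C(OCC(F)(F)F)C(F)(F)F
Why: Claisen-type trifluoroacetylation of the lithium enolate activates the lactone CH2, which after step 10 is the only carbon acid within reach of LiHMDS, since pivalates and benzylic ethers are not deprotonated at −78 °C.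

Step 22
Reactants: 28 trifluoroacetyl lactone
Product: 29 (4R,5S)-3-diazo-4-{[(BDB-Piv)methoxy]methyl}-5-ArSi-oxolan-2-one
Conditions: MsN3, Et3N, H2O (1 equiv), MeCN, rt
Reagents that add atoms: methanesulfonyl azide, CS(=O)(=O)N=[N+]=[N-]
Why: Detrifluoroacetylative (Regitz-type) diazo transfer: the 1,3-dicarbonyl enolate attacks the sulfonyl azide and the triazoline collapses with loss of the trifluoroacetyl group as its N-sulfonyl amide, under conditions that touch no other group.

Step 23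
Reactants: 29 α-diazolactone
Product: 30 (3S,3aR,6R,6aS)-6-(BDB-Piv)-3-ArSi-tetrahydro-1H,3H-furo[3,4-c]furan-1-one (6-aryl endo and 3-aryl exo)
Conditions: Rh2(OAc)4 (2 mol%), CH2Cl2, reflux, slow addition of 29
Reagents that add atoms: none
Why: Dirhodium tetraacetate expels N2 from the diazolactone to give an electrophilic rhodium carbene at C8, which inserts into one C7–H bond of the ArCH2–O–C9'H2 ether through a concerted, hydride-transfer-like three-centre transition state and forms the C7–C8 bond. The closest known reaction type is the dirhodium-catalysed 1,5 C–H insertion of α-diazo-γ-butyrolactones into benzylic ether C–H bonds, which gives endo-aryl furofuranones. The tetrahydrofuran O–C7–C8–C8'–C9' closes as a five-membered ring by 1,5-insertion, the only ring size the short tether allows, at a C–H bond activated both by the ether oxygen and by the electron-rich aryl group. C8 is dictated by C8' because a bicyclo[3.3.0] lactone can only be cis-fused, which places C9 and C7' cis on the new ring; C7 is set by the kinetic preference of this insertion for the aryl group on the concave (endo) face, cis to C9, the same preference that gives cis-dihydrobenzofurans in steps 3 and 8. The step needs insertion instead of 1,2-hydride migration from C8' or attack on an arene, and endo instead of exo aryl; the rigid trans-disubstituted lactone, the doubly activated C7–H bond and an acid-free carboxylate catalyst, which cannot epimerise C7, are what should secure both.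

Step 24
Reactants: 30 furofuranone
Product: 33 (2R,3S,4R)-2-(BDB-Piv)-4-(4-hydroxy-3-methoxybenzyl)oxolane-3-carboxylic acid, via phenol lactone 31 (not isolated), via quinone methide acid 32 (not isolated)
Conditions: NaBH4 (5 equiv), THF–iPrOH, 0 °C; then TBAF (1.2 equiv); 1 M HCl to pH 4
Reagents that add atoms: none
Why: Proposed new method: fluoride cleaves the aryl silyl ether, the phenoxide para to C7' expels the C9 carboxylate by 1,6-elimination to a para-quinone methide, and borohydride already present adds hydride to its exocyclic carbon, leaving C7'H2 and the free C9 acid with C8 (never enolisable as a carboxylate) and C8' intact; the closest known reaction types are the fluoride-triggered 1,6-elimination of para-silyloxybenzyl esters and the NaBH4 reduction of quinone methides to alkylphenols, and no other benzylic C–O bond can ionise this way because every other para oxygen is an ether.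

Step 25
Reactants: 33 seco acid
Product: 34 4-{[(3R,4R,5R)-5-{(2R,3S,2'S,3'R)-2'-[4-(benzyloxy)-3-methoxyphenyl]-3,3'-bis(hydroxymethyl)-7,7'-dimethoxy-2,3,2',3'-tetrahydro-2,5'-bi-1-benzofuran-5-yl}-4-(hydroxymethyl)oxolan-3-yl]methyl}-2-methoxyphenol
Conditions: LiAlH4 (excess), THF, 0 to 50 °C; Rochelle salt work-up
Reagents that add atoms: none
Why: Lithium aluminium hydride reduces the carboxylic acid to the C9 hydroxymethyl group and cleaves both pivalates in one operation, and no centre is epimerisable under these conditions.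

Step 26
Reactants: 34 O-benzyl target
Product: 35 CNP0395728.1, 4-{[(3R,4R,5R)-5-{(2R,3S,2'S,3'R)-2'-(4-hydroxy-3-methoxyphenyl)-3,3'-bis(hydroxymethyl)-7,7'-dimethoxy-2,3,2',3'-tetrahydro-2,5'-bi-1-benzofuran-5-yl}-4-(hydroxymethyl)oxolan-3-yl]methyl}-2-methoxyphenol
Conditions: H2 (1 atm), 10% Pd/C, EtOAc–MeOH, rt, neutral
Reagents that add atoms: none
Why: Hydrogenolysis of an aryl benzyl ether is much faster than that of the cyclic dialkyl-type benzylic ethers under neutral conditions, so the last phenol is released without opening the tetrahydrofuran or dihydrobenzofuran rings or epimerising C7.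

**Compound list**

1 | 4-(benzyloxy)-3-methoxybenzyl alcohol | OCc1ccc(OCc2ccccc2)c(OC)c1 | starting material
2 | 5-iodovanillin | O=Cc1cc(I)c(O)c(OC)c1 | starting material
3 | 4-{[4-(benzyloxy)-3-methoxybenzyl]oxy}-3-iodo-5-methoxybenzaldehyde | O=Cc1cc(I)c(OCc2ccc(OCc3ccccc3)c(OC)c2)c(OC)c1 | intermediate
4 | ethyl diazoacetate | CCOC(=O)C=[N+]=[N-] | starting material
5 | ethyl 2-(2-{[4-(benzyloxy)-3-methoxybenzyl]oxy}-5-formyl-3-methoxyphenyl)-2-diazoacetate | CCOC(=O)C(=[N+]=[N-])c1cc(C=O)cc(OC)c1OCc1ccc(OCc2ccccc2)c(OC)c1 | intermediate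
6 | ethyl (2S,3R)-2-[4-(benzyloxy)-3-methoxyphenyl]-5-formyl-7-methoxy-2,3-dihydro-1-benzofuran-3-carboxylate (cis) | O=Cc1cc(OC)c2c(c1)[C@@H](C(=O)OCC)[C@@H](c1ccc(OCc3ccccc3)c(OC)c1)O2 | intermediate
7 | ethyl (2S,3R)-2-[4-(benzyloxy)-3-methoxyphenyl]-5-(hydroxymethyl)-7-methoxy-2,3-dihydro-1-benzofuran-3-carboxylate (cis) | OCc1cc(OC)c2c(c1)[C@@H](C(=O)OCC)[C@@H](c1ccc(OCc3ccccc3)c(OC)c1)O2 | intermediate
8 | ethyl (2S,3S)-2-[4-(benzyloxy)-3-methoxyphenyl]-5-(hydroxymethyl)-7-methoxy-2,3-dihydro-1-benzofuran-3-carboxylate (trans) | OCc1cc(OC)c2c(c1)[C@H](C(=O)OCC)[C@@H](c1ccc(OCc3ccccc3)c(OC)c1)O2 | intermediate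
9 | ethyl (2S,3S)-2-[4-(benzyloxy)-3-methoxyphenyl]-5-[(4-formyl-2-iodo-6-methoxyphenoxy)methyl]-7-methoxy-2,3-dihydro-1-benzofuran-3-carboxylate | O=Cc1cc(I)c(OCc2cc(OC)c3c(c2)[C@H](C(=O)OCC)[C@@H](c2ccc(OCc4ccccc4)c(OC)c2)O3)c(OC)c1 | intermediate
10 | ethyl (2S,3S)-2-[4-(benzyloxy)-3-methoxyphenyl]-5-{[2-(1-diazo-2-ethoxy-2-oxoethyl)-4-formyl-6-methoxyphenoxy]methyl}-7-methoxy-2,3-dihydro-1-benzofuran-3-carboxylate | CCOC(=O)C(=[N+]=[N-])c1cc(C=O)cc(OC)c1OCc1cc(OC)c2c(c1)[C@H](C(=O)OCC)[C@@H](c1ccc(OCc3ccccc3)c(OC)c1)O2 | intermediate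
11 | diethyl (2R,3S,2'S,3'S)-2'-[4-(benzyloxy)-3-methoxyphenyl]-5-formyl-7,7'-dimethoxy-2,3,2',3'-tetrahydro-2,5'-bi-1-benzofuran-3,3'-dicarboxylate (inner cis, outer trans) | O=Cc1cc(OC)c2c(c1)[C@H](C(=O)OCC)[C@H](c1cc(OC)c3c(c1)[C@H](C(=O)OCC)[C@@H](c1ccc(OCc4ccccc4)c(OC)c1)O3)O2 | intermediate
12 | diethyl (2R,3R,2'S,3'S)-2'-[4-(benzyloxy)-3-methoxyphenyl]-5-formyl-7,7'-dimethoxy-2,3,2',3'-tetrahydro-2,5'-bi-1-benzofuran-3,3'-dicarboxylate (both trans) | O=Cc1cc(OC)c2c(c1)[C@@H](C(=O)OCC)[C@H](c1cc(OC)c3c(c1)[C@H](C(=O)OCC)[C@@H](c1ccc(OCc4ccccc4)c(OC)c1)O3)O2 | intermediate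
13 | [(2R,3S,2'S,3'R)-2'-[4-(benzyloxy)-3-methoxyphenyl]-7,7'-dimethoxy-2,3,2',3'-tetrahydro-2,5'-bi-1-benzofuran-3,3',5-triyl]trimethanol | OCc1cc(OC)c2c(c1)[C@@H](CO)[C@H](c1cc(OC)c3c(c1)[C@H](CO)[C@@H](c1ccc(OCc4ccccc4)c(OC)c1)O3)O2 | intermediate
14 | (2R,3S,2'S,3'R)-2'-[4-(benzyloxy)-3-methoxyphenyl]-3,3'-bis(hydroxymethyl)-7,7'-dimethoxy-2,3,2',3'-tetrahydro-2,5'-bi-1-benzofuran-5-carbaldehyde | O=Cc1cc(OC)c2c(c1)[C@@H](CO)[C@H](c1cc(OC)c3c(c1)[C@H](CO)[C@@H](c1ccc(OCc4ccccc4)c(OC)c1)O3)O2 | intermediate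
15 | bis-pivalate of 14 (BDB-Piv-carbaldehyde) | O=Cc1cc(OC)c2c(c1)[C@@H](COC(=O)C(C)(C)C)[C@H](c1cc(OC)c3c(c1)[C@H](COC(=O)C(C)(C)C)[C@@H](c1ccc(OCc4ccccc4)c(OC)c1)O3)O2 | intermediate
16 | BDB-Piv-methanol | OCc1cc(OC)c2c(c1)[C@@H](COC(=O)C(C)(C)C)[C@H](c1cc(OC)c3c(c1)[C@H](COC(=O)C(C)(C)C)[C@@H](c1ccc(OCc4ccccc4)c(OC)c1)O3)O2 | intermediate
17 | BDB-Piv-methyl 2,2,2-trichloroacetimidate | N=C(OCc1cc(OC)c2c(c1)[C@@H](COC(=O)C(C)(C)C)[C@H](c1cc(OC)c3c(c1)[C@H](COC(=O)C(C)(C)C)[C@@H](c1ccc(OCc4ccccc4)c(OC)c1)O3)O2)C(Cl)(Cl)Cl | intermediate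
18 | vanillin | O=Cc1ccc(O)c(OC)c1 | starting material
19 | 3-methoxy-4-[(triisopropylsilyl)oxy]benzaldehyde | O=Cc1ccc(O[Si](C(C)C)(C(C)C)C(C)C)c(OC)c1 | intermediate
20 | (S)-4-benzyl-1,3-oxazolidin-2-one | O=C1OC[C@H](Cc2ccccc2)N1 | starting material
21 | methyl 4-chloro-4-oxobutanoate | COC(=O)CCC(Cl)=O | starting material
22 | methyl 4-[(4S)-4-benzyl-2-oxo-1,3-oxazolidin-3-yl]-4-oxobutanoate | COC(=O)CCC(=O)N1C(=O)OC[C@@H]1Cc1ccccc1 | intermediate
23 | methyl (3S,4S)-3-{[(4S)-4-benzyl-2-oxo-1,3-oxazolidin-3-yl]carbonyl}-4-hydroxy-4-ArSi-butanoate (syn-aldol adduct, formed as its boron aldolate) | COC(=O)C[C@@H]([C@H](O)c1ccc(O[Si](C(C)C)(C(C)C)C(C)C)c(OC)c1)C(=O)N1C(=O)OC[C@@H]1Cc1ccccc1 | intermediate (not isolated)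
24 | (4S)-4-benzyl-3-{[(2S,3S)-2-ArSi-5-oxooxolan-3-yl]carbonyl}-1,3-oxazolidin-2-one | O=C1C[C@H](C(=O)N2C(=O)OC[C@@H]2Cc2ccccc2)[C@@H](c2ccc(O[Si](C(C)C)(C(C)C)C(C)C)c(OC)c2)O1 | intermediate
25 | (2S,3S)-2-ArSi-5-oxooxolane-3-carboxylic acid | O=C1C[C@H](C(=O)O)[C@@H](c2ccc(O[Si](C(C)C)(C(C)C)C(C)C)c(OC)c2)O1 | intermediate
26 | (4R,5S)-4-(hydroxymethyl)-5-ArSi-oxolan-2-one | O=C1C[C@H](CO)[C@@H](c2ccc(O[Si](C(C)C)(C(C)C)C(C)C)c(OC)c2)O1 | intermediate
27 | (4R,5S)-4-{[(BDB-Piv)methoxy]methyl}-5-ArSi-oxolan-2-one | COc1cc([C@H]2OC(=O)C[C@@H]2COCc2cc(OC)c3c(c2)[C@@H](COC(=O)C(C)(C)C)[C@H](c2cc(OC)c4c(c2)[C@H](COC(=O)C(C)(C)C)[C@@H](c2ccc(OCc5ccccc5)c(OC)c2)O4)O3)ccc1O[Si](C(C)C)(C(C)C)C(C)C | intermediate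
28 | 3-(trifluoroacetyl) derivative of 27 (C3 epimers and enol) | COc1cc([C@H]2OC(=O)C(C(=O)C(F)(F)F)[C@@H]2COCc2cc(OC)c3c(c2)[C@@H](COC(=O)C(C)(C)C)[C@H](c2cc(OC)c4c(c2)[C@H](COC(=O)C(C)(C)C)[C@@H](c2ccc(OCc5ccccc5)c(OC)c2)O4)O3)ccc1O[Si](C(C)C)(C(C)C)C(C)C | intermediate
29 | (4R,5S)-3-diazo-4-{[(BDB-Piv)methoxy]methyl}-5-ArSi-oxolan-2-one | COc1cc([C@H]2OC(=O)C(=[N+]=[N-])[C@@H]2COCc2cc(OC)c3c(c2)[C@@H](COC(=O)C(C)(C)C)[C@H](c2cc(OC)c4c(c2)[C@H](COC(=O)C(C)(C)C)[C@@H](c2ccc(OCc5ccccc5)c(OC)c2)O4)O3)ccc1O[Si](C(C)C)(C(C)C)C(C)C | intermediate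
30 | (3S,3aR,6R,6aS)-6-(BDB-Piv)-3-ArSi-tetrahydro-1H,3H-furo[3,4-c]furan-1-one (endo,exo) | COc1cc([C@@H]3[C@H]2CO[C@@H](c4cc(OC)c5c(c4)[C@@H](COC(=O)C(C)(C)C)[C@H](c6cc(OC)c7c(c6)[C@H](COC(=O)C(C)(C)C)[C@@H](c8ccc(OCc9ccccc9)c(OC)c8)O7)O5)[C@H]2C(=O)O3)ccc1O[Si](C(C)C)(C(C)C)C(C)C | intermediate
31 | desilylated 30: (3S,3aR,6R,6aS)-6-(BDB-Piv)-3-(4-hydroxy-3-methoxyphenyl)tetrahydro-1H,3H-furo[3,4-c]furan-1-one (as phenoxide) | COc1cc([C@@H]3[C@H]2CO[C@@H](c4cc(OC)c5c(c4)[C@@H](COC(=O)C(C)(C)C)[C@H](c6cc(OC)c7c(c6)[C@H](COC(=O)C(C)(C)C)[C@@H](c8ccc(OCc9ccccc9)c(OC)c8)O7)O5)[C@H]2C(=O)O3)ccc1O | intermediate (not isolated)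
32 | (2R,3S,4R)-2-(BDB-Piv)-4-[(3-methoxy-4-oxocyclohexa-2,5-dien-1-ylidene)methyl]oxolane-3-carboxylic acid (para-quinone methide, as carboxylate) | COC1=CC(=C[C@H]2CO[C@@H](c3cc(OC)c4c(c3)[C@@H](COC(=O)C(C)(C)C)[C@H](c3cc(OC)c5c(c3)[C@H](COC(=O)C(C)(C)C)[C@@H](c3ccc(OCc6ccccc6)c(OC)c3)O5)O4)[C@H]2C(=O)O)C=CC1=O | intermediate (not isolated)
33 | (2R,3S,4R)-2-(BDB-Piv)-4-(4-hydroxy-3-methoxybenzyl)oxolane-3-carboxylic acid | COc1cc(C[C@H]2CO[C@@H](c3cc(OC)c4c(c3)[C@@H](COC(=O)C(C)(C)C)[C@H](c3cc(OC)c5c(c3)[C@H](COC(=O)C(C)(C)C)[C@@H](c3ccc(OCc6ccccc6)c(OC)c3)O5)O4)[C@H]2C(=O)O)ccc1O | intermediate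
34 | O-benzyl ether of the target (benzyl on the phenol of the outer 2'-aryl group) | COc1cc(C[C@H]2CO[C@@H](c3cc(OC)c4c(c3)[C@@H](CO)[C@H](c3cc(OC)c5c(c3)[C@H](CO)[C@@H](c3ccc(OCc6ccccc6)c(OC)c3)O5)O4)[C@H]2CO)ccc1O | intermediate
35 | CNP0395728.1, 4-{[(3R,4R,5R)-5-{(2R,3S,2'S,3'R)-2'-(4-hydroxy-3-methoxyphenyl)-3,3'-bis(hydroxymethyl)-7,7'-dimethoxy-2,3,2',3'-tetrahydro-2,5'-bi-1-benzofuran-5-yl}-4-(hydroxymethyl)oxolan-3-yl]methyl}-2-methoxyphenol | COc1cc(C[C@H]2CO[C@@H](c3cc(OC)c4c(c3)[C@@H](CO)[C@H](c3cc(OC)c5c(c3)[C@H](CO)[C@@H](c3ccc(O)c(OC)c3)O5)O4)[C@H]2CO)ccc1O | target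

**Step count and risks**

Total: 26 steps. Longest linear sequence: 21 steps (steps 1–14 and 20–26); the lactone branch (steps 15–19) has 5 steps.

1. Step 24 (proposed new method). What may go wrong: base-induced tautomerisation of the quinone methide to a vinylphenol with loss of the C8' centre, oligomerisation of the quinone methide before hydride capture, or borohydride attack on the lactone carbonyl before desilylation. Fallback by known chemistry, setting out from 30: hydrogenolysis (H2, Pd(OH)2/C, EtOAc–AcOH, rt) should cleave the benzylic lactone C7'–O bond, a benzylic carboxylate and the most labile benzylic C–O bond present, together with the benzyl ether, to give the silyl-protected seco acid F1. LiAlH4 in THF then reduces the acid and removes both pivalates to give the triisopropylsilyl ether of the target F2. TBAF buffered with AcOH releases the last phenol, and the sequence comes back to the route at 35.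

2. Step 23. What may go wrong: 1,2-hydride migration from C8' to the carbene (butenolide formation), carbene dimerisation on a substrate of this size, or erosion of the endo facial preference at C7. Fallback, setting out from 26 and 15: silylation (TBSCl, imidazole, DMF) gives the tert-butyldimethylsilyl ether F3. Its lithium enolate (LDA, THF, −78 °C) adds to aldehyde 15 to give the aldol adduct F4, and Dess–Martin periodinane oxidises this to the β-keto lactone F5, in which C8 is freely epimerisable. HF·pyridine removes the alkyl silyl ether to give the hydroxy keto lactone F6, which closes through its C8-cis epimer to the cis-fused bicyclic hemiketal F7. Et3SiH with BF3·OEt2 in CH2Cl2 at −78 °C then reduces the aryl-stabilised C7 oxocarbenium ion from the convex face, which places the aryl group endo, and the sequence comes back to the route at 30.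

3. Step 20. What may go wrong: rearrangement of the electron-rich imidate to the N-benzyl trichloroacetamide, Friedel–Crafts self-condensation of the benzylic cation, or acid-induced opening of a dihydrobenzofuran. Fallback, setting out from 26 and 15: the alcohol is converted (TMSCl, Et3N, CH2Cl2) into the trimethylsilyl ether F8. F8 and aldehyde 15 are treated with Et3SiH and catalytic TMSOTf in CH2Cl2 at −78 °C; in this reductive etherification the mixed acetal-derived oxocarbenium ion is reduced as it forms, so no free benzylic cation accumulates. The product is 27, where the route is rejoined; steps 13 and 14 are then not needed.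

**Further compounds**

F1 | step 24 | (2R,3S,4R)-2-{(2R,3S,2'S,3'R)-2'-(4-hydroxy-3-methoxyphenyl)-7,7'-dimethoxy-3,3'-bis[(pivaloyloxy)methyl]-2,3,2',3'-tetrahydro-2,5'-bi-1-benzofuran-5-yl}-4-{3-methoxy-4-[(triisopropylsilyl)oxy]benzyl}oxolane-3-carboxylic acid | COc1cc(C[C@H]2CO[C@@H](c3cc(OC)c4c(c3)[C@@H](COC(=O)C(C)(C)C)[C@H](c3cc(OC)c5c(c3)[C@H](COC(=O)C(C)(C)C)[C@@H](c3ccc(O)c(OC)c3)O5)O4)[C@H]2C(=O)O)ccc1O[Si](C(C)C)(C(C)C)C(C)C
F2 | step 24 | triisopropylsilyl ether of 35 (silyl group on the phenol of the C7' benzyl ring) | COc1cc(C[C@H]2CO[C@@H](c3cc(OC)c4c(c3)[C@@H](CO)[C@H](c3cc(OC)c5c(c3)[C@H](CO)[C@@H](c3ccc(O)c(OC)c3)O5)O4)[C@H]2CO)ccc1O[Si](C(C)C)(C(C)C)C(C)C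
F3 | step 23 | (4R,5S)-4-{[(tert-butyldimethylsilyl)oxy]methyl}-5-ArSi-oxolan-2-one | O=C1C[C@H](CO[Si](C)(C)C(C)(C)C)[C@@H](c2ccc(O[Si](C(C)C)(C(C)C)C(C)C)c(OC)c2)O1
F4 | step 23 | (4R,5S)-3-[(BDB-Piv)(hydroxy)methyl]-4-{[(tert-butyldimethylsilyl)oxy]methyl}-5-ArSi-oxolan-2-one (mixture at C3 and the carbinol carbon) | O=C1C(C(O)c2cc(OC)c3c(c2)[C@@H](COC(=O)C(C)(C)C)[C@H](c2cc(OC)c4c(c2)[C@H](COC(=O)C(C)(C)C)[C@@H](c2ccc(OCc5ccccc5)c(OC)c2)O4)O3)[C@H](CO[Si](C)(C)C(C)(C)C)[C@@H](c2ccc(O[Si](C(C)C)(C(C)C)C(C)C)c(OC)c2)O1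
F5 | step 23 | (4R,5S)-3-[(BDB-Piv)carbonyl]-4-{[(tert-butyldimethylsilyl)oxy]methyl}-5-ArSi-oxolan-2-one | O=C1C(C(=O)c2cc(OC)c3c(c2)[C@@H](COC(=O)C(C)(C)C)[C@H](c2cc(OC)c4c(c2)[C@H](COC(=O)C(C)(C)C)[C@@H](c2ccc(OCc5ccccc5)c(OC)c2)O4)O3)[C@H](CO[Si](C)(C)C(C)(C)C)[C@@H](c2ccc(O[Si](C(C)C)(C(C)C)C(C)C)c(OC)c2)O1
F6 | step 23 | (4R,5S)-3-[(BDB-Piv)carbonyl]-4-(hydroxymethyl)-5-ArSi-oxolan-2-one | O=C1C(C(=O)c2cc(OC)c3c(c2)[C@@H](COC(=O)C(C)(C)C)[C@H](c2cc(OC)c4c(c2)[C@H](COC(=O)C(C)(C)C)[C@@H](c2ccc(OCc5ccccc5)c(OC)c2)O4)O3)[C@H](CO)[C@@H](c2ccc(O[Si](C(C)C)(C(C)C)C(C)C)c(OC)c2)O1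
F7 | step 23 | 6-hydroxy derivative of 30 (cis-fused bicyclic hemiketal, mixture at the hemiketal carbon) | COc1cc([C@@H]3[C@H]2COC(O)(c4cc(OC)c5c(c4)[C@@H](COC(=O)C(C)(C)C)[C@H](c6cc(OC)c7c(c6)[C@H](COC(=O)C(C)(C)C)[C@@H](c8ccc(OCc9ccccc9)c(OC)c8)O7)O5)[C@H]2C(=O)O3)ccc1O[Si](C(C)C)(C(C)C)C(C)C
F8 | step 20 | (4R,5S)-4-{[(trimethylsilyl)oxy]methyl}-5-ArSi-oxolan-2-one | O=C1C[C@H](CO[Si](C)(C)C)[C@@H](c2ccc(O[Si](C(C)C)(C(C)C)C(C)C)c(OC)c2)O1
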